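**Retrosynthetic overview**
1. The C1–C8 bond is made last: ring B of the bicyclo[3.3.1]nonane closes when the acyl-bearing enol carbon of a dearomatised, C5-quaternary acylphloroglucinol captures a tertiary C8 carbocation, as in the biosynthesis, with C7 already set.
2. The cation precursor (tertiary alkoxide, then mesylate) comes from double MeLi addition to an enol δ-lactone that ties O4 to C8; this temporary lactone relays stereochemistry from C5 to C7 (enolate prenylation trans to the C5 prenyl).
3. The lactone comes from deoxycohumulone and acryloyl chloride by O4-acylation and a catalytic enantioselective dearomative intramolecular Michael addition, which sets C5.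
4. Deoxycohumulone comes from phloroglucinol, isobutyryl chloride and two prenyl bromides.
5. Ring order: aromatic ring A (bought) → temporary lactone ring (opened again) → carbocyclic ring B.

Assumption: the target is secohyperforin written as its C4-enol; enolised triketones are written as one tautomer, salts 13–16 with lithium counter-ions, and the pseudoenantiomer of the cinchona catalyst of step 3 that delivers the (4aS) lactone is fixed in a first screen.

**Step 1**
Reactants: 1 phloroglucinol; 2 isobutyryl chloride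
Product: 3 phlorisobutyrophenone (2-methyl-1-(2,4,6-trihydroxyphenyl)propan-1-one)
Conditions: AlCl3 (3.5 equiv), PhNO2/CH2Cl2, 0 → 45 °C; aq. HCl
Reagents that add atoms: isobutyryl chloride 2, CC(C)C(Cl)=O
Why: Friedel–Crafts C-acylation of the very electron-rich arene; the ketone formed is deactivated as its AlCl3 chelate, so the reaction stops at mono-acylation, and no stereocentre is created.

**Step 2**
Reactants: 3 phlorisobutyrophenone; 4 prenyl bromide (2.1 equiv)
Product: 6 deoxycohumulone (2-methyl-1-[2,4,6-trihydroxy-3,5-bis(3-methylbut-2-en-1-yl)phenyl]propan-1-one), via monoprenyl ketone 5 (not isolated)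
Conditions: prenyl bromide, 10% aq. KOH, 0 °C
Reagents that add atoms: prenyl bromide 4, CC(C)=CCBr
Why: C-alkylation of the ambident phloroglucinolate by SN2 at the allylic bromide (aqueous hydroxide solvates the oxygens and directs attack to carbon), first to 5 and then to the symmetric 3,5-diprenyl ketone 6; no stereocentre is created.

**Step 3**
Reactants: 6 deoxycohumulone; 7 acryloyl chloride
Product: 9 enol lactone (4aS)-7-hydroxy-4a,8-bis(3-methylbut-2-en-1-yl)-6-(2-methylpropanoyl)-4,4a-dihydro-2H-chromene-2,5(3H)-dione, via aryl acrylate 8 (not isolated)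
Conditions: acryloyl chloride (1.05 equiv), Cs2CO3 (1.2 equiv), N-(9-anthracenylmethyl)cinchoninium or N-(9-anthracenylmethyl)cinchonidinium chloride (10 mol%; the pseudoenantiomer that gives the (4aS) lactone), toluene/CH2Cl2, −40 °C
Reagents that add atoms: acryloyl chloride 7, C=CC(Cl)=O
Why: Proposed new method: the para-hydroxyl, the only one not hydrogen-bonded to the ketone, is acylated to the achiral aryl acrylate 8, whose phenolate, ion-paired with the chiral ammonium cation, adds through one of its two homotopic prenyl-bearing ring carbons to the tethered acrylate (dearomatising 6-endo-trig intramolecular Michael addition), creating the quaternary centre C4a (S) under catalyst control; the closest known reaction type is the cinchona phase-transfer-catalysed enantioselective alkylative dearomatisation of 3,5-diprenylated acylphloroglucinols with unsaturated aldehydes.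

**Step 4**
Reactants: 9 enol lactone; 4 prenyl bromide
Product: 10 prenylated lactone (3S,4aR)-7-hydroxy-3,4a,8-tris(3-methylbut-2-en-1-yl)-6-(2-methylpropanoyl)-4,4a-dihydro-2H-chromene-2,5(3H)-dione
Conditions: LiN(iPr)2 (2.2 equiv), THF/DMPU, −78 °C; prenyl bromide (1.2 equiv), −78 → −50 °C; aq. NH4Cl
Reagents that add atoms: prenyl bromide 4, CC(C)=CCBr
Why: Diastereoselective SN2 alkylation of a lactone lithium enolate (the first equivalent of base only turns the acidic acyl-enol into an unreactive triacylmethanide): the C4a prenyl group stands pseudo-axial on the half-chair lactone and blocks one face, so prenyl bromide enters trans to it and sets C3 as S, the future C7 centre.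

**Step 5**
Reactants: 10 prenylated lactone; 11 methyllithium; 12 methanesulfonyl chloride
Product: 17 secohyperforin (1R,5R,7S)-4-hydroxy-8,8-dimethyl-3,5,7-tris(3-methylbut-2-en-1-yl)-1-(2-methylpropanoyl)bicyclo[3.3.1]non-3-ene-2,9-dione, via methyl ketone dienolate 13 (not isolated), via tertiary alkoxide 14 (not isolated), via tertiary mesylate 15 (not isolated), via tertiary carbocation 16 (not isolated)
Conditions: MeLi (3.1 equiv), THF, −78 °C, 1 h; then MsCl (1.3 equiv), −78 → 0 °C; aq. NH4Cl
Reagents that add atoms: methyllithium 11, [Li]C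
Why: Proposed new method: deprotonation and two MeLi additions open the vinylogous-anhydride lactone to the tertiary alkoxide 14, its mesylate 15 ionises (SN1) to the same tertiary C8 carbocation 16 that the biosynthesis reaches by prenyl transfer, and the lithium dienolate captures it at the acyl-bearing carbon through a chair transition state with the C7 prenyl group equatorial, which forms the C1–C8 bond and fixes C1 as R (C5 and C7 are carried over, and closure at C3 would force that prenyl group axial); the closest known reaction types are the double addition of organolithiums to enol lactones and the ionisation of tertiary mesylates of dearomatised acylphloroglucinols to bicyclo[3.3.1]nonane triones.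

**Compound list**
1 | phloroglucinol (benzene-1,3,5-triol) | Oc1cc(O)cc(O)c1 | starting material
2 | isobutyryl chloride (2-methylpropanoyl chloride) | CC(C)C(Cl)=O | starting material
3 | phlorisobutyrophenone, 2-methyl-1-(2,4,6-trihydroxyphenyl)propan-1-one | CC(C)C(=O)c1c(O)cc(O)cc1O | intermediate
4 | prenyl bromide (1-bromo-3-methylbut-2-ene) | CC(C)=CCBr | starting material
5 | monoprenyl ketone, 2-methyl-1-[2,4,6-trihydroxy-3-(3-methylbut-2-en-1-yl)phenyl]propan-1-one (not isolated) | CC(C)C(=O)c1c(O)cc(O)c(CC=C(C)C)c1O | intermediate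
6 | deoxycohumulone, 2-methyl-1-[2,4,6-trihydroxy-3,5-bis(3-methylbut-2-en-1-yl)phenyl]propan-1-one | CC(C)C(=O)c1c(O)c(CC=C(C)C)c(O)c(CC=C(C)C)c1O | intermediate
7 | acryloyl chloride (prop-2-enoyl chloride) | C=CC(Cl)=O | starting material
8 | aryl acrylate, 3,5-dihydroxy-2,6-bis(3-methylbut-2-en-1-yl)-4-(2-methylpropanoyl)phenyl prop-2-enoate (not isolated) | C=CC(=O)Oc1c(CC=C(C)C)c(O)c(C(=O)C(C)C)c(O)c1CC=C(C)C | intermediate
9 | enol lactone, (4aS)-7-hydroxy-4a,8-bis(3-methylbut-2-en-1-yl)-6-(2-methylpropanoyl)-4,4a-dihydro-2H-chromene-2,5(3H)-dione | CC(C)=CCC1=C2OC(=O)CC[C@@]2(CC=C(C)C)C(=O)C(C(=O)C(C)C)=C1O | intermediate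
10 | prenylated lactone, (3S,4aR)-7-hydroxy-3,4a,8-tris(3-methylbut-2-en-1-yl)-6-(2-methylpropanoyl)-4,4a-dihydro-2H-chromene-2,5(3H)-dione | CC(C)=CCC1=C2OC(=O)[C@@H](CC=C(C)C)C[C@@]2(CC=C(C)C)C(=O)C(C(=O)C(C)C)=C1O | intermediate
11 | methyllithium | [Li]C | starting material
12 | methanesulfonyl chloride | CS(Cl)(=O)=O | starting material
13 | methyl ketone dienolate, dilithium salt of (6R)-6-[(2S)-2-acetyl-5-methylhex-4-en-1-yl]-3,5-dihydroxy-4,6-bis(3-methylbut-2-en-1-yl)-2-(2-methylpropanoyl)cyclohexa-2,4-dien-1-one (not isolated) | [Li+].[Li+].CC(C)=CCC1=C([O-])[C@@](CC=C(C)C)(C[C@H](CC=C(C)C)C(C)=O)C(=O)C(C(=O)C(C)C)=C1[O-] | intermediate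
14 | tertiary alkoxide, trilithium salt of (6R)-3,5-dihydroxy-6-[(2S)-2-(2-hydroxypropan-2-yl)-5-methylhex-4-en-1-yl]-4,6-bis(3-methylbut-2-en-1-yl)-2-(2-methylpropanoyl)cyclohexa-2,4-dien-1-one (not isolated) | [Li+].[Li+].[Li+].CC(C)=CCC1=C([O-])[C@@](CC=C(C)C)(C[C@H](CC=C(C)C)C(C)(C)[O-])C(=O)C(C(=O)C(C)C)=C1[O-] | intermediate
15 | tertiary mesylate, dilithium dienolate of the methanesulfonate ester of the tertiary alcohol of 14, configuration (6R, chain 2S) unchanged (not isolated) | [Li+].[Li+].CC(C)=CCC1=C([O-])[C@@](CC=C(C)C)(C[C@H](CC=C(C)C)C(C)(C)OS(C)(=O)=O)C(=O)C(C(=O)C(C)C)=C1[O-] | intermediate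
16 | tertiary carbocation, C8 cation from 15 by loss of mesylate, lithium dienolate, both stereocentres as in 15 (not isolated) | [Li+].CC(C)=CCC1=C([O-])[C@@](CC=C(C)C)(C[C@H](CC=C(C)C)[C+](C)C)C(=O)C(C(=O)C(C)C)=C1[O-] | intermediate
17 | secohyperforin, (1R,5R,7S)-4-hydroxy-8,8-dimethyl-3,5,7-tris(3-methylbut-2-en-1-yl)-1-(2-methylpropanoyl)bicyclo[3.3.1]non-3-ene-2,9-dione | CC(C)=CCC1=C(O)[C@@]2(CC=C(C)C)C[C@H](CC=C(C)C)C(C)(C)[C@@](C(=O)C(C)C)(C1=O)C2=O | target

**Totals**
Total step count: 5. Longest linear sequence: 5 (1 → 3 → 6 → 9 → 10 → 17).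

**Steps most likely to fail**

Step 3 (enantioselectivity of the intramolecular dearomative Michael addition, and a racemic background cyclisation). The fallback sets out from 6 and forms the C–C bond first and intermolecularly. Phase-transfer Michael addition of 6 to 1,1,1,3,3,3-hexafluoropropan-2-yl acrylate (whichever of the same two cinchona salts delivers the (1S) adduct, Cs2CO3, toluene, −40 °C) gives the dearomatised ester, 1,1,1,3,3,3-hexafluoropropan-2-yl 3-[(1S)-2,4-dihydroxy-1,3-bis(3-methylbut-2-en-1-yl)-5-(2-methylpropanoyl)-6-oxocyclohexa-2,4-dien-1-yl]propanoate F1. Its activated ester is then displaced by the neighbouring O4 enol (cat. DMAP, CH2Cl2), and the route is rejoined at 9.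

Step 4 (the lactone enolate can undergo retro-Michael re-aromatisation or alkylate sluggishly). The fallback sets out from 9 and avoids a free enolate. LiN(iPr)2 is added to 9 in the presence of Me3SiCl at −78 °C (in-situ quench) to give the bis-silylated ketene acetal, (4aR)-4a,8-bis(3-methylbut-2-en-1-yl)-6-(2-methylpropanoyl)-2,7-bis[(trimethylsilyl)oxy]-4,4a-dihydro-5H-chromen-5-one F2. F2 is prenylated with prenyl bromide 4 and ZnBr2 in CH2Cl2 (Lewis-acid-mediated SN1-type alkylation of a silyl ketene acetal, same facial bias) and desilylated on work-up, and the route is rejoined at 10.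

Step 5 (the cation may be captured by O4 instead of C1, or the alkoxide may not be mesylated selectively). The fallback sets out from 10 and runs the sequence stepwise through the O-cyclised isomer. MeLi addition with an aqueous NH4Cl quench gives the tertiary alcohol, (6R)-3,5-dihydroxy-6-[(2S)-2-(2-hydroxypropan-2-yl)-5-methylhex-4-en-1-yl]-4,6-bis(3-methylbut-2-en-1-yl)-2-(2-methylpropanoyl)cyclohexa-2,4-dien-1-one F3. Camphorsulfonic acid (5 mol%, CH2Cl2, 0 °C) closes F3 through O4 to the pyran, (3S,4aR)-7-hydroxy-2,2-dimethyl-3,4a,8-tris(3-methylbut-2-en-1-yl)-6-(2-methylpropanoyl)-2,3,4,4a-tetrahydro-5H-chromen-5-one F4. Me3SiOTf with 2,6-di-tert-butylpyridine (CH2Cl2, −40 °C) then silylates the enolised triketone and re-ionises the tertiary C8–O bond, and the silyl dienol ether captures the cation at carbon (SN1 α-tert-alkylation, O-to-C transfer under thermodynamic control); the route is rejoined at 17.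

**Further compounds**
F1 | step 3 | 1,1,1,3,3,3-hexafluoropropan-2-yl 3-[(1S)-2,4-dihydroxy-1,3-bis(3-methylbut-2-en-1-yl)-5-(2-methylpropanoyl)-6-oxocyclohexa-2,4-dien-1-yl]propanoate | CC(C)=CCC1=C(O)[C@@](CC=C(C)C)(CCC(=O)OC(C(F)(F)F)C(F)(F)F)C(=O)C(C(=O)C(C)C)=C1O
F2 | step 4 | (4aR)-4a,8-bis(3-methylbut-2-en-1-yl)-6-(2-methylpropanoyl)-2,7-bis[(trimethylsilyl)oxy]-4,4a-dihydro-5H-chromen-5-one | CC(C)=CCC1=C2OC(O[Si](C)(C)C)=CC[C@@]2(CC=C(C)C)C(=O)C(C(=O)C(C)C)=C1O[Si](C)(C)C
F3 | step 5 | (6R)-3,5-dihydroxy-6-[(2S)-2-(2-hydroxypropan-2-yl)-5-methylhex-4-en-1-yl]-4,6-bis(3-methylbut-2-en-1-yl)-2-(2-methylpropanoyl)cyclohexa-2,4-dien-1-one | CC(C)=CCC1=C(O)[C@@](CC=C(C)C)(C[C@H](CC=C(C)C)C(C)(C)O)C(=O)C(C(=O)C(C)C)=C1O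
F4 | step 5 | (3S,4aR)-7-hydroxy-2,2-dimethyl-3,4a,8-tris(3-methylbut-2-en-1-yl)-6-(2-methylpropanoyl)-2,3,4,4a-tetrahydro-5H-chromen-5-one | CC(C)=CCC1=C2OC(C)(C)[C@@H](CC=C(C)C)C[C@@]2(CC=C(C)C)C(=O)C(C(=O)C(C)C)=C1O
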